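**Retrosynthetic overview**

- Ring A (C1 OH, C2 O-aryl, C3 Br, C4 Br, C5 H, C6 Br) carries no carbon substituent. Its C3–C6 run Br, Br, H, Br is the C2–C5 chain of 2,3,5-tribromothiophene, which leaves C1–C2 as a two-carbon alkyne unit.
- C1–OH is taken back to a C1–B(pin) group, oxidised in the last step.
- Ring A, the only ring made, is closed by [4+2] cycloaddition and SO2 loss between 2,3,5-tribromothiophene 1,1-dioxide and the (2,4-dibromophenoxy)ethynyl boronate, forming C1–C6 and C2–C3. Ring B is bought as 2,4-dibromophenol.
- The alkynyl boronate comes from 2,4-dibromophenol by O-vinylation, bromination–dehydrobromination, and elimination to the acetylide with borylation. The sulfone comes from peracid oxidation of tribromothiophene.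

Key step: step 5

Remark on the chemistry (assumption): the 2-bromovinyl ether of step 2 is drawn as its Z isomer, the expected main product; any E isomer formed with it is carried into step 3, since both lead to the same alkyne.

**Step 1**
Reactants: 1 2,4-dibromophenol; 2 2,4,6-trivinylcyclotriboroxane–pyridine complex
Product: 3 2,4-dibromo-1-(ethenyloxy)benzene
Conditions: Cu(OAc)2 (1 equiv), pyridine, CH2Cl2, air, rt
Reagents that add atoms: none
Why: Chan–Lam–Evans oxidative O-vinylation, in which phenoxide and a vinyl group delivered from boron are joined by C–O reductive elimination at copper and air returns the metal to divalent copper; at room temperature the two aryl bromides should be inert to copper.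

**Step 2**
Reactants: 3 2,4-dibromo-1-(ethenyloxy)benzene
Product: 5 (Z)-2,4-dibromo-1-[(2-bromoethenyl)oxy]benzene, via dibromoethyl ether 4 (not isolated)
Conditions: Br2 (1.0 equiv), CH2Cl2, −78 °C; then iPr2NEt, −78 to 40 °C
Reagents that add atoms: bromine, BrBr
Why: Bromine should add to the enol ether double bond far faster than it substitutes the deactivated, para-blocked ring B, and the hindered amine then removes HBr through loss of the anomeric bromide, the classical bromination–dehydrobromination of vinyl ethers to 2-bromovinyl ethers.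

**Step 3**
Reactants: 5 (Z)-2,4-dibromo-1-[(2-bromoethenyl)oxy]benzene; 6 2-isopropoxy-4,4,5,5-tetramethyl-1,3,2-dioxaborolane
Product: 10 2-[(2,4-dibromophenoxy)ethynyl]-4,4,5,5-tetramethyl-1,3,2-dioxaborolane, via ethynyl ether 7 (not isolated), via lithium acetylide 8 (not isolated), via lithium borate 9 (not isolated)
Conditions: LiN(SiMe3)2 (2.2 equiv), THF, −78 to 0 °C; 6, −78 °C; HCl·Et2O (1.2 equiv), −78 °C to rt
Reagents that add atoms: none
Why: Anti elimination of HBr (the hydrogen on the oxygen-bearing carbon is anti to bromide in the Z isomer) should give ethynyl ether 7, which a second equivalent of silylamide deprotonates to acetylide 8; this base neither exchanges nor ortho-metalates the aryl bromides, and the acetylide is borylated in the standard way for alkynyl pinacolboronates, by addition to the isopropoxyborolane (borate 9) and release with anhydrous HCl.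

**Step 4**
Reactants: 11 2,3,5-tribromothiophene
Product: 13 2,3,5-tribromothiophene 1,1-dioxide, via thiophene 1-oxide 12 (not isolated)
Conditions: (CF3CO)2O, 50% aq H2O2, CH2Cl2, 0 °C to rt
Reagents that add atoms: trifluoroperacetic acid, OOC(=O)C(F)(F)F (formed in the flask from trifluoroacetic anhydride and hydrogen peroxide)
Why: Electrophilic S-oxidation with the strongest common peracid, needed for a thiophene deactivated by three bromines; the S-oxide 12 should be oxidised faster than the thiophene, and bromine at both α-positions should keep the dioxide from dimerising.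

**Step 5**
Reactants: 13 2,3,5-tribromothiophene 1,1-dioxide; 10 2-[(2,4-dibromophenoxy)ethynyl]-4,4,5,5-tetramethyl-1,3,2-dioxaborolane
Product: 15 2-[3,4,6-tribromo-2-(2,4-dibromophenoxy)phenyl]-4,4,5,5-tetramethyl-1,3,2-dioxaborolane, via thiabicycloheptadiene dioxide 14 (not isolated)
Conditions: PhMe, 80 °C, Ar (10 in slight excess)
Reagents that add atoms: none
Why: The diene of 13, made electron-poor by the SO2 group and three bromines, should undergo an inverse-electron-demand [4+2] cycloaddition with the oxygen-donor alkyne 10, forming C1–C6 and C2–C3 of ring A in the bridged adduct 14, which loses SO2 by cheletropic extrusion and is aromatic at once. The closest known reactions are the benzannulation of halogenated thiophene 1,1-dioxides with alkynes and the cycloaddition of alkynylboronates with 2-pyrones to give arylboronates. Ring A is therefore closed by intermolecular [4+2] cycloaddition followed by loss of the one-atom sulfur bridge, and no stereocenter remains because both bridgehead carbons of 14 become aromatic. The step needs the boron-bearing alkyne carbon to bond to thiophene C5 and the oxygen-bearing carbon to C2. Oxygen donation makes the boron-bearing carbon the nucleophilic end that leads bond formation; C5, next to C4–H, is less crowded than C2 beside C3–Br, and attack there places the developing negative charge on C2 and C4 and keeps it off the bromine-bearing C3. Unlike an alkyl ynol ether, 10 cannot fragment by retro-ene loss of an alkene to a ketene, so the cross reaction should prevail over decomposition.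

**Step 6**
Reactants: 15 2-[3,4,6-tribromo-2-(2,4-dibromophenoxy)phenyl]-4,4,5,5-tetramethyl-1,3,2-dioxaborolane
Product: 16 3,4,6-tribromo-2-(2,4-dibromophenoxy)phenol
Conditions: 30% aq H2O2, then 2 M aq NaOH, THF, 0 °C; dilute HCl work-up
Reagents that add atoms: hydrogen peroxide, OO
Why: Boronate oxidation, in which hydroperoxide adds to boron and the aryl group migrates from boron to oxygen at the same carbon; having peroxide present before the base, and working cold, should let oxidation outrun protodeboronation of this 2,6-disubstituted electron-poor arylboronate.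

**Compound list**

1 | 2,4-dibromophenol | Oc1ccc(Br)cc1Br | starting material
2 | 2,4,6-trivinylcyclotriboroxane–pyridine complex | C=CB1OB(C=C)OB(C=C)O1.c1ccncc1 | starting material
3 | 2,4-dibromo-1-(ethenyloxy)benzene | C=COc1ccc(Br)cc1Br | intermediate
4 | 2,4-dibromo-1-(1,2-dibromoethoxy)benzene (racemic) | BrCC(Br)Oc1ccc(Br)cc1Br | intermediate (not isolated)
5 | (Z)-2,4-dibromo-1-[(2-bromoethenyl)oxy]benzene | Br/C=C\Oc1ccc(Br)cc1Br | intermediate
6 | 2-isopropoxy-4,4,5,5-tetramethyl-1,3,2-dioxaborolane | CC(C)OB1OC(C)(C)C(C)(C)O1 | starting material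
7 | 2,4-dibromo-1-(ethynyloxy)benzene | C#COc1ccc(Br)cc1Br | intermediate (not isolated)
8 | lithium (2,4-dibromophenoxy)acetylide | [Li]C#COc1ccc(Br)cc1Br | intermediate (not isolated)
9 | lithium [(2,4-dibromophenoxy)ethynyl](isopropoxy)(pinacolato)borate | [Li+].CC(C)O[B-]1(C#COc2ccc(Br)cc2Br)OC(C)(C)C(C)(C)O1 | intermediate (not isolated)
10 | 2-[(2,4-dibromophenoxy)ethynyl]-4,4,5,5-tetramethyl-1,3,2-dioxaborolane | CC1(C)OB(C#COc2ccc(Br)cc2Br)OC1(C)C | intermediate
11 | 2,3,5-tribromothiophene | Brc1cc(Br)c(Br)s1 | starting material
12 | 2,3,5-tribromothiophene 1-oxide (racemic at sulfur) | O=S1C(Br)=CC(Br)=C1Br | intermediate (not isolated)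
13 | 2,3,5-tribromothiophene 1,1-dioxide | O=S1(=O)C(Br)=CC(Br)=C1Br | intermediate
14 | 1,2,4-tribromo-6-(2,4-dibromophenoxy)-5-(4,4,5,5-tetramethyl-1,3,2-dioxaborolan-2-yl)-7-thiabicyclo[2.2.1]hepta-2,5-diene 7,7-dioxide (racemic) | O=S1(=O)C2(Br)C(Br)=CC1(Br)C(B3OC(C)(C)C(C)(C)O3)=C2Oc1ccc(Br)cc1Br | intermediate (not isolated)
15 | 2-[3,4,6-tribromo-2-(2,4-dibromophenoxy)phenyl]-4,4,5,5-tetramethyl-1,3,2-dioxaborolane | CC1(C)OB(OC1(C)C)c1c(Br)cc(Br)c(Br)c1Oc1ccc(Br)cc1Br | intermediate
16 | 3,4,6-tribromo-2-(2,4-dibromophenoxy)phenol | Oc1c(Br)cc(Br)c(Br)c1Oc1ccc(Br)cc1Br | target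

**Step count and risks**

Total step count: 6. Longest linear sequence: 5 steps (steps 1, 2, 3, 5, 6); the sulfone branch (step 4) joins at step 5.

Steps most likely to fail:

1. Step 5. The cycloaddition may run in the reverse orientation, with the boron-bearing carbon bonding to thiophene C2 and giving the 3,5,6-tribromo ring, or dimerisation of the diene may outrun the cross reaction. Fallback, setting out from 1 and coming back at 16: nucleophilic aromatic substitution of 1 on commercial 3-bromo-2-fluorobenzaldehyde (K2CO3, DMAc, 120 °C) should give 3-bromo-2-(2,4-dibromophenoxy)benzaldehyde F1. Baeyer–Villiger oxidation (mCPBA, CH2Cl2) with migration of the aryloxy-substituted ring should give 3-bromo-2-(2,4-dibromophenoxy)phenyl formate F2, and methanolysis (K2CO3, MeOH) should give 3-bromo-2-(2,4-dibromophenoxy)phenol F3. Bromination (Br2, 2 equiv, AcOH) is directed by the free hydroxyl to its open para and ortho positions, C4 and C6, and should give 16. This fixes the ring A pattern by ordinary directing effects and needs no cycloaddition.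

2. Step 3. Boron may be lost from the push–pull alkynyl boronate by protonolysis during the acidic release from borate 9, or by hydrolysis on isolation. Fallback, setting out from 5 and coming back at 15: acetylide 8 is generated as in step 3 and quenched with Bu3SnCl instead of the borolane, with neutral work-up, to give tributyl[(2,4-dibromophenoxy)ethynyl]stannane F4. Cycloaddition of F4 with 13 (PhMe, 80 °C) should pass through the stannylated thiabicycloheptadiene dioxide F5 (not isolated) and, after SO2 loss, give tributyl[3,4,6-tribromo-2-(2,4-dibromophenoxy)phenyl]stannane F6; the tin-bearing carbon is again the nucleophilic and bulkier end. Tin–boron exchange with BCl3 (CH2Cl2, −78 °C to rt) should give dichloro[3,4,6-tribromo-2-(2,4-dibromophenoxy)phenyl]borane F7 (not isolated), which pinacol converts into 15.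

3. Step 4. S-oxidation of the electron-poor thiophene may stay incomplete while the dioxide decomposes or dimerises under prolonged acidic oxidising conditions. Fallback, setting out from 11 and coming back at 13: twofold α-bromine–lithium exchange (n-BuLi, 2.1 equiv, THF, −78 °C) should give 3-bromo-2,5-dilithiothiophene F8 (not isolated), silylated with Me3SiCl to 3-bromo-2,5-bis(trimethylsilyl)thiophene F9. This more electron-rich, α-shielded thiophene should be oxidised by mCPBA (CH2Cl2) to 3-bromo-2,5-bis(trimethylsilyl)thiophene 1,1-dioxide F10. Ipso-bromodesilylation at both α-positions (Br2, AgBF4, CH2Cl2) should then give 13.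

**Further compounds**

F1 | step 5 | 3-bromo-2-(2,4-dibromophenoxy)benzaldehyde | O=Cc1cccc(Br)c1Oc1ccc(Br)cc1Br
F2 | step 5 | 3-bromo-2-(2,4-dibromophenoxy)phenyl formate | O=COc1cccc(Br)c1Oc1ccc(Br)cc1Br
F3 | step 5 | 3-bromo-2-(2,4-dibromophenoxy)phenol | Oc1cccc(Br)c1Oc1ccc(Br)cc1Br
F4 | step 3 | tributyl[(2,4-dibromophenoxy)ethynyl]stannane | CCCC[Sn](CCCC)(CCCC)C#COc1ccc(Br)cc1Br
F5 | step 3 | 1,2,4-tribromo-6-(2,4-dibromophenoxy)-5-(tributylstannyl)-7-thiabicyclo[2.2.1]hepta-2,5-diene 7,7-dioxide (racemic) | O=S1(=O)C2(Br)C(Br)=CC1(Br)C([Sn](CCCC)(CCCC)CCCC)=C2Oc1ccc(Br)cc1Br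
F6 | step 3 | tributyl[3,4,6-tribromo-2-(2,4-dibromophenoxy)phenyl]stannane | CCCC[Sn](CCCC)(CCCC)c1c(Br)cc(Br)c(Br)c1Oc1ccc(Br)cc1Br
F7 | step 3 | dichloro[3,4,6-tribromo-2-(2,4-dibromophenoxy)phenyl]borane | ClB(Cl)c1c(Br)cc(Br)c(Br)c1Oc1ccc(Br)cc1Br
F8 | step 4 | 3-bromo-2,5-dilithiothiophene | [Li]c1cc(Br)c([Li])s1
F9 | step 4 | 3-bromo-2,5-bis(trimethylsilyl)thiophene | C[Si](C)(C)c1cc(Br)c([Si](C)(C)C)s1
F10 | step 4 | 3-bromo-2,5-bis(trimethylsilyl)thiophene 1,1-dioxide | C[Si](C)(C)C1=CC(Br)=C([Si](C)(C)C)S1(=O)=O
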